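**Retrosynthetic overview**
1. Target 16 ⇐ cyclohexene peroxide 14 by a final Schenck ene reaction and hydroperoxide reduction, which turns the tetrasubstituted ring olefin into the tertiary allylic alcohol and exocyclic methylene, as in the presumed biogenesis.
2. The 1,2-dioxane of 14 ⇐ 6-exo attack of the C6 tertiary hydroperoxide on C3 of the C1–C3 propionate terminus (the biogenetic ring closure), run on a cis-β-lactone instead of the 2-enoate so that C2 and C3 are transferred stereospecifically.
3. C6–OOH ⇐ Co/O2/Et3SiH hydroperoxysilylation of the 1,1-disubstituted olefin of β-lactone 10; 10 ⇐ catalytic asymmetric propanoyl chloride–aldehyde cyclocondensation on aldehyde 7.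
4. Aldehyde 7 ⇐ dihydro-β-ionone 1 (methylenation, allylic lithiation/oxirane, oxidation).
5. Ring order: cyclohexene ring bought in 1 → β-lactone (step 4, temporary) → 1,2-dioxane (step 6).

Assumption: locants C1–C8 follow the acid chain of the target (C1 ester carbon, C3 and C6 the peroxide carbons) and C1′ is the carbinol carbon; the C6 descriptor of 14 (6S) becomes 6R in 15/16 only because the CIP ranking changes when C1′ is oxygenated.
Assumption: O-TMS-quinidine is a catalyst made by silylating quinidine (not counted as a step); step 5 is a pure addition (alkene + O2 + Et3SiH) and forms nothing beside its product.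

Two stereocentres are not controlled by this route: C6 (step 5) and C1′ (step 7) each form about 1:1 and the wanted isomer is separated. C2 and C3 are set by catalyst control in step 4 and carried through stereospecifically.

**Step 1**
Reactants: 1 dihydro-β-ionone [4-(2,6,6-trimethylcyclohex-1-en-1-yl)butan-2-one]
Product: 2 2-(3-methylbut-3-en-1-yl)-1,3,3-trimethylcyclohex-1-ene
Conditions: Ph3PCH3Br, KOt-Bu, THF, 0 °C → rt
Reagents that add atoms: methyltriphenylphosphonium bromide, C[P+](c1ccccc1)(c1ccccc1)c1ccccc1.[Br-]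
Why: Wittig methylenation of an unhindered methyl ketone installs the CH2 that later becomes the C6 methyl; no stereocentre is formed.

**Step 2**
Reactants: 2 2-(3-methylbut-3-en-1-yl)-1,3,3-trimethylcyclohex-1-ene; 3 oxirane
Product: 6 4-methylidene-6-(2,6,6-trimethylcyclohex-1-en-1-yl)hexan-1-ol, via allyllithium 4 (not isolated), via lithium alkoxide 5 (not isolated)
Conditions: n-BuLi, TMEDA, hexane, rt; then oxirane, THF, −78 → 0 °C; then H2O
Reagents that add atoms: none
Why: Allylic lithiation of the 2-methyl-1-alkene at its methyl group (kinetically preferred over CH2 and over the allylic positions of the tetrasubstituted olefin, as in the C-10 lithiation of limonene) gives a 2-substituted allyllithium with equivalent termini, and SN2 opening of oxirane adds C3–C4; no stereocentre is formed.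

**Step 3**
Reactants: 6 4-methylidene-6-(2,6,6-trimethylcyclohex-1-en-1-yl)hexan-1-ol
Product: 7 4-methylidene-6-(2,6,6-trimethylcyclohex-1-en-1-yl)hexanal
Conditions: TEMPO (10 mol%), PhI(OAc)2, CH2Cl2, rt
Reagents that add atoms: none
Why: TEMPO/PhI(OAc)2 oxidation takes the primary alcohol to the aldehyde without touching either olefin; no stereocentre is formed.

**Step 4**
Reactants: 7 4-methylidene-6-(2,6,6-trimethylcyclohex-1-en-1-yl)hexanal; 8 propanoyl chloride
Product: 10 (3S,4R)-3-methyl-4-[3-methylidene-5-(2,6,6-trimethylcyclohex-1-en-1-yl)pentyl]oxetan-2-one (cis-β-lactone), via methylketene 9 (not isolated)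
Conditions: O-TMS-quinidine (10 mol%), LiI, i-Pr2NEt, CH2Cl2/Et2O, −78 °C
Reagents that add atoms: none
Why: Cinchona-alkaloid/lithium-salt catalysed acyl halide–aldehyde cyclocondensation (Wynberg-type ketene–aldehyde [2+2] through the alkaloid-bound enolate of methylketene) gives the cis-lactone under catalyst control, the (3S,4R) sense being assigned to O-TMS-quinidine by analogy (O-TMS-quinine gives the mirror image); these centres become C2 and C3.

**Step 5**
Reactants: 10 (3S,4R)-3-methyl-4-[3-methylidene-5-(2,6,6-trimethylcyclohex-1-en-1-yl)pentyl]oxetan-2-one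
Product: 11 (3S,4R)-3-methyl-4-[3-methyl-3-(triethylsilylperoxy)-5-(2,6,6-trimethylcyclohex-1-en-1-yl)pentyl]oxetan-2-one (1:1 mixture at the peroxy carbon)
Conditions: Co(thd)2 (5 mol%), Et3SiH, O2 (1 atm), ClCH2CH2Cl, rt
Reagents that add atoms: dioxygen, O=O; triethylsilane, CC[SiH](CC)CC
Why: Isayama–Mukaiyama hydroperoxysilylation (Co–H hydrogen-atom transfer, Markovnikov) converts only the 1,1-disubstituted olefin, leaving the tetrasubstituted ring olefin and the lactone, and the planar tertiary radical is trapped by O2 without facial bias, so C6 forms 1:1 and is sorted out after ring closure.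

**Step 6**
Reactants: 11 (3S,4R)-3-methyl-4-[3-methyl-3-(triethylsilylperoxy)-5-(2,6,6-trimethylcyclohex-1-en-1-yl)pentyl]oxetan-2-one
Product: 14 methyl (2S)-2-[(3S,6S)-6-methyl-6-[2-(2,6,6-trimethylcyclohex-1-en-1-yl)ethyl]-1,2-dioxan-3-yl]propanoate (6-methyl cis to H-3), via caesium peroxide 12 (not isolated), via caesium carboxylate 13 (not isolated)
Conditions: CsF, 18-crown-6 (10 mol%), DMF (0.01 M), 0 °C → rt; then MeI, rt; SiO2 chromatography
Reagents that add atoms: iodomethane, CI
Why: Proposed new method: fluoride unmasks the tertiary peroxide anion (too weakly basic to enolise the lactone), which attacks the lactone C4 (target C3) in a 6-exo-tet SN2 with alkyl–oxygen cleavage and inversion (4R → 3S) while C2 is untouched, driven by ring strain and the carboxylate leaving group; the closest known reactions are the alkyl–oxygen SN2 opening of β-lactones by weakly basic O-nucleophiles (carboxylates, phenoxides) with inversion and the intramolecular alkylation of hydroperoxides by secondary sulfonates or halides to 1,2-dioxanes; the carboxylate is methylated in the same flask and the 3,6-diastereomeric C6 epimer from step 5 is removed by chromatography.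

**Step 7**
Reactants: 14 methyl (2S)-2-[(3S,6S)-6-methyl-6-[2-(2,6,6-trimethylcyclohex-1-en-1-yl)ethyl]-1,2-dioxan-3-yl]propanoate
Product: 16 methyl (2S)-2-[(3S,6R)-6-[2-[(1S)-1-hydroxy-2,2-dimethyl-6-methylidenecyclohexyl]ethyl]-6-methyl-1,2-dioxan-3-yl]propanoate (target), via allylic hydroperoxide 15 (not isolated)
Conditions: O2, TPP (1 mol%), white LED, CH2Cl2, −20 °C; then PPh3, 0 °C; preparative HPLC
Reagents that add atoms: dioxygen, O=O
Why: Schenck ene reaction of singlet oxygen at the only electron-rich (tetrasubstituted) olefin, with C–O bond formation at the chain-bearing ring carbon and hydrogen transfer from the ring methyl to give the exocyclic methylene, followed by PPh3 reduction of the hydroperoxide with retention while the dialkyl peroxide survives; the remote dioxane does not differentiate the olefin faces, so the (1S)-carbinol is about half of this regioisomer and is separated from its 1R epimer and from regioisomeric ene products by HPLC.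

**Compound list**
1 | dihydro-β-ionone, 4-(2,6,6-trimethylcyclohex-1-en-1-yl)butan-2-one | CC(=O)CCC1=C(C)CCCC1(C)C | starting material
2 | 2-(3-methylbut-3-en-1-yl)-1,3,3-trimethylcyclohex-1-ene | C=C(C)CCC1=C(C)CCCC1(C)C | intermediate
3 | oxirane (ethylene oxide) | C1CO1 | starting material
4 | [2-methylidene-4-(2,6,6-trimethylcyclohex-1-en-1-yl)butyl]lithium (allyllithium) | [Li]CC(=C)CCC1=C(C)CCCC1(C)C | intermediate
5 | lithium 4-methylidene-6-(2,6,6-trimethylcyclohex-1-en-1-yl)hexan-1-olate | [Li+].[O-]CCCC(=C)CCC1=C(C)CCCC1(C)C | intermediate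
6 | 4-methylidene-6-(2,6,6-trimethylcyclohex-1-en-1-yl)hexan-1-ol | OCCCC(=C)CCC1=C(C)CCCC1(C)C | intermediate
7 | 4-methylidene-6-(2,6,6-trimethylcyclohex-1-en-1-yl)hexanal | O=CCCC(=C)CCC1=C(C)CCCC1(C)C | intermediate
8 | propanoyl chloride | CCC(=O)Cl | starting material
9 | methylketene (prop-1-en-1-one) | CC=C=O | intermediate
10 | (3S,4R)-3-methyl-4-[3-methylidene-5-(2,6,6-trimethylcyclohex-1-en-1-yl)pentyl]oxetan-2-one | C[C@@H]1C(=O)O[C@@H]1CCC(=C)CCC2=C(C)CCCC2(C)C | intermediate
11 | (3S,4R)-3-methyl-4-[3-methyl-3-(triethylsilylperoxy)-5-(2,6,6-trimethylcyclohex-1-en-1-yl)pentyl]oxetan-2-one, 1:1 at the peroxy carbon | C[C@@H]1C(=O)O[C@@H]1CCC(C)(OO[Si](CC)(CC)CC)CCC2=C(C)CCCC2(C)C | intermediate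
12 | caesium peroxide of 11 (Et3Si replaced by Cs+), 1:1 at the peroxy carbon | C[C@@H]1C(=O)O[C@@H]1CCC(C)(O[O-])CCC2=C(C)CCCC2(C)C.[Cs+] | intermediate
13 | caesium (2S)-2-[(3S)-6-methyl-6-[2-(2,6,6-trimethylcyclohex-1-en-1-yl)ethyl]-1,2-dioxan-3-yl]propanoate, 1:1 at C6 | CC1=C(CCC2(C)CC[C@@H]([C@H](C)C(=O)[O-])OO2)C(C)(C)CCC1.[Cs+] | intermediate
14 | methyl (2S)-2-[(3S,6S)-6-methyl-6-[2-(2,6,6-trimethylcyclohex-1-en-1-yl)ethyl]-1,2-dioxan-3-yl]propanoate | CC1=C(CC[C@@]2(C)CC[C@@H]([C@H](C)C(=O)OC)OO2)C(C)(C)CCC1 | intermediate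
15 | methyl (2S)-2-[(3S,6R)-6-[2-(1-hydroperoxy-2,2-dimethyl-6-methylidenecyclohexyl)ethyl]-6-methyl-1,2-dioxan-3-yl]propanoate, both C1′ epimers | C=C1CCCC(C)(C)C1(OO)CC[C@@]1(C)CC[C@@H]([C@H](C)C(=O)OC)OO1 | intermediate
16 | methyl (2S)-2-[(3S,6R)-6-[2-[(1S)-1-hydroxy-2,2-dimethyl-6-methylidenecyclohexyl]ethyl]-6-methyl-1,2-dioxan-3-yl]propanoate | C=C1CCCC(C)(C)[C@@]1(O)CC[C@@]1(C)CC[C@@H]([C@H](C)C(=O)OC)OO1 | target

**Step count and risks**
Total steps: 7. Longest linear sequence: 7 (fully linear from 1).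

Steps most likely to fail:

Step 6 (peroxide SN2 on the β-lactone is unprecedented; intermolecular acyl attack or lactone elimination could compete). The fallback sets out from aldehyde 7 and uses the conventional peroxy-Michael closure. Wittig olefination of 7 with methyl 2-(triphenylphosphoranylidene)propanoate gives methyl (2E)-2-methyl-6-methylidene-8-(2,6,6-trimethylcyclohex-1-en-1-yl)oct-2-enoate F1. Co(thd)2/Et3SiH/O2 then gives racemic methyl (2E)-2,6-dimethyl-6-(triethylsilylperoxy)-8-(2,6,6-trimethylcyclohex-1-en-1-yl)oct-2-enoate F2. TBAF frees methyl (2E)-6-hydroperoxy-2,6-dimethyl-8-(2,6,6-trimethylcyclohex-1-en-1-yl)oct-2-enoate F3, which cyclises with Et2NH in CF3CH2OH by 6-exo conjugate addition and protonation. C2/C3 control is lost in this variant, so the (2S*,3S*,6S*) diastereomer is isolated by chromatography and resolved on a chiral stationary phase; the route is rejoined at 14.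

Step 7 (three regioisomeric ene products are possible and C1′ is formed without facial control). The fallback sets out from 14 and puts C1′ under reagent control. Shi epoxidation (fructose-derived ketone, Oxone; or mCPBA with separation) gives methyl (2S)-2-[(3S,6R)-6-methyl-6-[2-[(1S,6R)-2,2,6-trimethyl-7-oxabicyclo[4.1.0]heptan-1-yl]ethyl]-1,2-dioxan-3-yl]propanoate F4. TMSOTf/2,6-lutidine opens the epoxide at the methyl-bearing carbon and removes a methyl proton, giving methyl (2S)-2-[(3S,6R)-6-[2-[(1S)-2,2-dimethyl-6-methylidene-1-(trimethylsilyloxy)cyclohexyl]ethyl]-6-methyl-1,2-dioxan-3-yl]propanoate F5. Citric acid in MeOH removes the silyl group; the route is rejoined at 16.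

Step 2 (lithiation could also occur at the ring-allylic positions or at the chain CH2). The fallback sets out from 1 and replaces metalation by a sigmatropic route. Corey–Chaykovsky methylenation (Me3S+ I−, n-BuLi) gives 2-methyl-2-[2-(2,6,6-trimethylcyclohex-1-en-1-yl)ethyl]oxirane F6. Et2Al(TMP) isomerises it to 2-methylidene-4-(2,6,6-trimethylcyclohex-1-en-1-yl)butan-1-ol F7. Ethyl vinyl ether/Hg(OAc)2 gives the allyl vinyl ether 2-[3-(ethenyloxymethyl)but-3-en-1-yl]-1,3,3-trimethylcyclohex-1-ene F8, and heating (Claisen rearrangement) delivers the aldehyde; the route is rejoined at 7.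

**Further compounds**
F1 | step 6 | methyl (2E)-2-methyl-6-methylidene-8-(2,6,6-trimethylcyclohex-1-en-1-yl)oct-2-enoate | COC(=O)/C(C)=C/CCC(=C)CCC1=C(C)CCCC1(C)C
F2 | step 6 | methyl (2E)-2,6-dimethyl-6-(triethylsilylperoxy)-8-(2,6,6-trimethylcyclohex-1-en-1-yl)oct-2-enoate (racemic) | COC(=O)/C(C)=C/CCC(C)(OO[Si](CC)(CC)CC)CCC1=C(C)CCCC1(C)C
F3 | step 6 | methyl (2E)-6-hydroperoxy-2,6-dimethyl-8-(2,6,6-trimethylcyclohex-1-en-1-yl)oct-2-enoate (racemic) | COC(=O)/C(C)=C/CCC(C)(OO)CCC1=C(C)CCCC1(C)C
F4 | step 7 | methyl (2S)-2-[(3S,6R)-6-methyl-6-[2-[(1S,6R)-2,2,6-trimethyl-7-oxabicyclo[4.1.0]heptan-1-yl]ethyl]-1,2-dioxan-3-yl]propanoate | C[C@@]12CCCC(C)(C)[C@@]1(O2)CC[C@@]1(C)CC[C@@H]([C@H](C)C(=O)OC)OO1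
F5 | step 7 | methyl (2S)-2-[(3S,6R)-6-[2-[(1S)-2,2-dimethyl-6-methylidene-1-(trimethylsilyloxy)cyclohexyl]ethyl]-6-methyl-1,2-dioxan-3-yl]propanoate | C=C1CCCC(C)(C)[C@@]1(O[Si](C)(C)C)CC[C@@]1(C)CC[C@@H]([C@H](C)C(=O)OC)OO1
F6 | step 2 | 2-methyl-2-[2-(2,6,6-trimethylcyclohex-1-en-1-yl)ethyl]oxirane (racemic) | CC1(CCC2=C(C)CCCC2(C)C)CO1
F7 | step 2 | 2-methylidene-4-(2,6,6-trimethylcyclohex-1-en-1-yl)butan-1-ol | OCC(=C)CCC1=C(C)CCCC1(C)C
F8 | step 2 | 2-[3-(ethenyloxymethyl)but-3-en-1-yl]-1,3,3-trimethylcyclohex-1-ene | C=COCC(=C)CCC1=C(C)CCCC1(C)C
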